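Assumption: the facial sense of the two reagent-controlled steps that no simple model predicts (step 7, lithio-enamine alkylation; step 11, alkaloid-catalysed methanolysis) is taken as drawn. In both cases the mirror-image controller (L-valine tert-butyl ester, (DHQ)2AQN) is commercial and can be swapped in without changing the route.

## Retrosynthetic overview

1. Chromanone numbering is used throughout (O1, C2, C3, C4, C4a, C5–C8, C8a; ring A = carbocycle, ring B = dihydropyranone). Ring B is opened at O1–C8a, which corresponds to cyclodehydration of a syn-β-hydroxyacyl chain whose C2/C3 centres come unchanged from an Evans syn aldol (fragment C, 28).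
2. C4–C4a is cut as a C-acylation of the ring A trione 30 with acid 28.
3. Ring A is cut at C6–C7 (Dieckmann) and C4a–C5 (crossed Claisen, the key union). This gives the quaternary keto ester 11 (fragment A) and the phenylglutarate acyl donor 19 (fragment B), two pieces of comparable size.
4. Fragment A comes from methyl acetoacetate, (S)-lavandulyl iodide (Evans deconjugative prenylation) and prenyl bromide (valine-enamine alkylation sets C8). Fragment B comes from benzaldehyde and methyl acetoacetate via 3-phenylglutaric anhydride, whose desymmetrisation sets the benzylic centre.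
5. Ring A forms first (step 20) and ring B last (step 23).

## Fragment A (steps 1–7)

Step 1
Reactants: 1 3-methylbut-2-enoyl chloride
Product: 2 (S)-4-benzyl-3-(3-methylbut-2-enoyl)oxazolidin-2-one
Conditions: (S)-4-benzyloxazolidin-2-one, n-BuLi, THF, −78 °C; then 1, −78 → 0 °C
Reagents that add atoms: (S)-4-benzyloxazolidin-2-one, O=C1N[C@@H](Cc2ccccc2)CO1
Why: N-acylation of the lithiated Evans auxiliary by the acid chloride, with no new stereocentre.

Step 2
Reactants: 2 (S)-4-benzyl-3-(3-methylbut-2-enoyl)oxazolidin-2-one; 3 prenyl bromide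
Product: 4 (S)-4-benzyl-3-[(2S)-5-methyl-2-(prop-1-en-2-yl)hex-4-enoyl]oxazolidin-2-one
Conditions: NaHMDS (1.05 equiv), THF, −78 °C; 3, −78 → −40 °C; NH4Cl quench at low temperature
Reagents that add atoms: none
Why: Evans asymmetric alkylation in its deconjugative mode: the chelated Z sodium dienolate reacts at the α-carbon on the face away from the benzyl group, which sets the lavandulyl centre (2S here, R in the target after the priority change) and moves the alkene out of conjugation.

Step 3
Reactants: 4 (S)-4-benzyl-3-[(2S)-5-methyl-2-(prop-1-en-2-yl)hex-4-enoyl]oxazolidin-2-one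
Product: 5 (S)-lavandulol [(2S)-5-methyl-2-(prop-1-en-2-yl)hex-4-en-1-ol]
Conditions: LiBH4, MeOH (1.1 equiv), Et2O, 0 °C
Reagents that add atoms: none
Why: Reductive cleavage of the imide by borohydride gives the primary alcohol and returns the auxiliary without touching the stereocentre.

Step 4
Reactants: 5 (S)-lavandulol
Product: 6 (S)-lavandulyl iodide [(3S)-3-(iodomethyl)-2,6-dimethylhepta-1,5-diene]
Conditions: PPh3, I2, imidazole, CH2Cl2, 0 °C
Reagents that add atoms: iodine, [I][I]
Why: Appel-type (Garegg–Samuelsson) iodination displaces the activated primary oxygen by SN2 and leaves the alkenes and the adjacent stereocentre untouched.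

Step 5
Reactants: 6 (S)-lavandulyl iodide; 7 methyl acetoacetate
Product: 8 methyl (4R)-2-acetyl-7-methyl-4-(prop-1-en-2-yl)oct-6-enoate (both C2 epimers)
Conditions: 7 (1.5 equiv), NaH, THF/DMF, 0 → 60 °C
Reagents that add atoms: none
Why: Acetoacetic ester alkylation: the soft, weakly basic enolate substitutes the β-branched primary iodide by SN2, and the new C2 centre is erased in the next step.

Step 6
Reactants: 8 methyl (4R)-2-acetyl-7-methyl-4-(prop-1-en-2-yl)oct-6-enoate
Product: 9 methyl (Z)-3-{[(2R)-1-tert-butoxy-3-methyl-1-oxobutan-2-yl]amino}-2-[(2R)-5-methyl-2-(prop-1-en-2-yl)hex-4-en-1-yl]but-2-enoate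
Conditions: D-valine tert-butyl ester, BF3·OEt2 (cat.), benzene, reflux, Dean–Stark
Reagents that add atoms: D-valine tert-butyl ester, CC(C)[C@@H](N)C(=O)OC(C)(C)C
Why: Ketone–amine condensation gives the hydrogen-bonded Z enamino ester, a single planar nucleophile that carries the chiral controller.

Step 7
Reactants: 9 the valine enamino ester; 3 prenyl bromide
Product: 11 methyl (2S,4R)-2-acetyl-7-methyl-2-(3-methylbut-2-en-1-yl)-4-(prop-1-en-2-yl)oct-6-enoate (fragment A), via ketimine 10 (not isolated)
Conditions: LDA (1.1 equiv), toluene, −78 °C; HMPA (1.0 equiv); 3, −78 → −55 °C; then 1 M HCl, THF, 0 °C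
Reagents that add atoms: water, O
Why: Koga asymmetric alkylation of a chelated lithio-enamine: the valine isopropyl group shields one face, so the reactive allylic bromide sets the quaternary centre (future C8, S), and mild imine hydrolysis returns the methyl ketone.

## Fragment B (steps 8–14)

Step 8
Reactants: 12 benzaldehyde; 7 methyl acetoacetate
Product: 13 dimethyl 2,4-diacetyl-3-phenylpentanedioate (stereoisomer mixture)
Conditions: 7 (2.1 equiv), piperidine (cat.), MeOH, rt
Reagents that add atoms: none
Why: Knoevenagel condensation followed by Michael addition of a second acetoacetate builds the 3-phenylglutarate carbon chain.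

Step 9
Reactants: 13 dimethyl 2,4-diacetyl-3-phenylpentanedioate
Product: 14 3-phenylglutaric acid
Conditions: NaOH (50% aq), EtOH, reflux; then conc. HCl
Reagents that add atoms: sodium hydroxide, [Na+].[OH-]
Why: Hydroxide-induced retro-Claisen loss of both acetyl groups, together with saponification, gives the achiral diacid.

Step 10
Reactants: 14 3-phenylglutaric acid
Product: 15 3-phenylglutaric anhydride (4-phenyloxane-2,6-dione)
Conditions: Ac2O, reflux
Reagents that add atoms: none
Why: Anhydride exchange and cyclodehydration give the six-membered prochiral anhydride.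

Step 11
Reactants: 15 3-phenylglutaric anhydride
Product: 16 (S)-5-methoxy-5-oxo-3-phenylpentanoic acid
Conditions: MeOH (10 equiv), hydroquinidine anthraquinone-1,4-diyl diether (DHQD)2AQN (0.3 equiv), Et2O, −40 °C
Reagents that add atoms: methanol, CO
Why: Cinchona-alkaloid-catalysed desymmetrising methanolysis opens one enantiotopic carbonyl of the anhydride and so sets the benzylic stereocentre.

Step 12
Reactants: 16 (S)-5-methoxy-5-oxo-3-phenylpentanoic acid
Product: 17 1-tert-butyl 5-methyl (R)-3-phenylpentanedioate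
Conditions: tert-butyl 2,2,2-trichloroacetimidate, BF3·OEt2 (cat.), CH2Cl2/cyclohexane, rt
Reagents that add atoms: tert-butyl 2,2,2-trichloroacetimidate, CC(C)(C)OC(=N)C(Cl)(Cl)Cl
Why: Acid-catalysed O-tert-butylation of the free acid by the imidate masks the arm that ends as the target's carboxylic acid (the descriptor changes by priority only).

Step 13
Reactants: 17 1-tert-butyl 5-methyl (R)-3-phenylpentanedioate
Product: 18 (R)-5-tert-butoxy-5-oxo-3-phenylpentanoic acid
Conditions: LiOH, THF/H2O, 0 °C → rt; then 1 M HCl to pH 3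
Reagents that add atoms: lithium hydroxide, [Li+].[OH-]
Why: Chemoselective saponification cleaves the unhindered methyl ester while the tert-butyl ester is inert, and the β-stereocentre cannot epimerise.

Step 14
Reactants: 18 (R)-5-tert-butoxy-5-oxo-3-phenylpentanoic acid
Product: 19 tert-butyl (R)-5-(1H-benzotriazol-1-yl)-5-oxo-3-phenylpentanoate (fragment B)
Conditions: 1H-benzotriazole, DCC, CH2Cl2, 0 °C → rt
Reagents that add atoms: 1H-benzotriazole, c1ccc2[nH]nnc2c1
Why: Carbodiimide coupling gives a Katritzky N-acylbenzotriazole, a neutral and storable C-acylating agent made under conditions too mild to re-form the symmetric anhydride.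

## Fragment C (steps 15–18)

Step 15
Reactants: 20 propionyl chloride
Product: 21 (S)-4-benzyl-3-propionyloxazolidin-2-one
Conditions: (S)-4-benzyloxazolidin-2-one, n-BuLi, THF, −78 °C; then 20, −78 → 0 °C
Reagents that add atoms: (S)-4-benzyloxazolidin-2-one, O=C1N[C@@H](Cc2ccccc2)CO1
Why: N-acylation of the lithiated Evans auxiliary.

Step 16
Reactants: 21 (S)-4-benzyl-3-propionyloxazolidin-2-one; 22 acetaldehyde
Product: 25 (S)-4-benzyl-3-[(2S,3R)-3-hydroxy-2-methylbutanoyl]oxazolidin-2-one, via Z-boron enolate 23 (not isolated), via boron aldolate 24 (not isolated)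
Conditions: Bu2BOTf, Et3N, CH2Cl2, −78 → 0 °C; 22, −78 → 0 °C; then H2O2, MeOH, pH 7 buffer
Reagents that add atoms: none
Why: Evans syn aldol through a Zimmerman–Traxler chair of the Z boron enolate sets both future ring B centres (2S,3R in the acyl chain, which are C3 S and C2 R of the target).

Step 17
Reactants: 25 the syn aldol adduct
Product: 26 (S)-4-benzyl-3-[(2S,3R)-3-(tert-butyldimethylsilyloxy)-2-methylbutanoyl]oxazolidin-2-one
Conditions: TBSOTf, 2,6-lutidine, CH2Cl2, 0 °C
Reagents that add atoms: tert-butyldimethylsilyl triflate, CC(C)(C)[Si](C)(C)OS(=O)(=O)C(F)(F)F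
Why: Silylation of the secondary alcohol blocks retro-aldol and elimination in the later acylation.

Step 18
Reactants: 26 the TBS-protected aldol imide
Product: 28 (2S,3R)-3-(tert-butyldimethylsilyloxy)-2-methylbutanoic acid (fragment C), via peroxy acid 27 (not isolated)
Conditions: LiOH, H2O2, THF/H2O, 0 °C; Na2SO3; then 1 M HCl
Reagents that add atoms: hydrogen peroxide, OO
Why: Hydroperoxide attacks the exocyclic imide carbonyl selectively, and sulfite reduction of the peracid gives the acid without α-epimerisation.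

## Fragment union and endgame (steps 19–23)

Step 19
Reactants: 11 fragment A keto ester; 19 fragment B acylbenzotriazole
Product: 29 1-tert-butyl 9-methyl (3R,8S)-8-(3-methylbut-2-en-1-yl)-8-[(2R)-5-methyl-2-(prop-1-en-2-yl)hex-4-en-1-yl]-5,7-dioxo-3-phenylnonanedioate
Conditions: MgBr2·OEt2 (2.5 equiv), i-Pr2NEt (3 equiv), CH2Cl2, rt
Reagents that add atoms: none
Why: Crossed Claisen C-acylation by soft enolisation: magnesium chelation of the keto ester lets the amine deprotonate the only enolisable position (the acetyl CH3, future C4a), which takes the acyl group from 19 to form C4a–C5 with no stereocentre at risk.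

Step 20
Reactants: 29 the open-chain β-diketone diester
Product: 30 tert-butyl (3R)-3-{(5S)-2,4-dihydroxy-5-(3-methylbut-2-en-1-yl)-5-[(2R)-5-methyl-2-(prop-1-en-2-yl)hex-4-en-1-yl]-6-oxocyclohexa-1,3-dien-1-yl}-3-phenylpropanoate
Conditions: LDA (3.5 equiv), THF, −78 → 0 °C; then 1 M HCl
Reagents that add atoms: none
Why: Dieckmann cyclisation of a Hauser–Harris β-diketone dianion: the terminal C6 carbanion (C8 has no hydrogen) attacks the C7 methyl ester to close ring A, the tert-butyl ester survives as its inert lithium enolate, and deprotonation of the trione drives the closure.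

Step 21
Reactants: 30 ring A trione; 28 fragment C acid
Product: 31 tert-butyl (3R)-3-{(5S)-3-[(2S,3R)-3-(tert-butyldimethylsilyloxy)-2-methylbutanoyl]-2,4-dihydroxy-5-(3-methylbut-2-en-1-yl)-5-[(2R)-5-methyl-2-(prop-1-en-2-yl)hex-4-en-1-yl]-6-oxocyclohexa-1,3-dien-1-yl}-3-phenylpropanoate
Conditions: DCC (1.2 equiv), DMAP (1.2 equiv), CH2Cl2, 0 °C → rt
Reagents that add atoms: none
Why: Steglich O-acylation followed by DMAP-mediated O-to-C acyl migration places the acyl group on C4a, the only unsubstituted nucleophilic carbon, to give the chelated 2-acyl trione in which C3 is shielded from enolisation.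

Step 22
Reactants: 31 the acylated trione tert-butyl ester
Product: 33 (3R)-3-{(5S)-3-[(2S,3R)-3-(tert-butyldimethylsilyloxy)-2-methylbutanoyl]-2,4-dihydroxy-5-(3-methylbut-2-en-1-yl)-5-[(2R)-5-methyl-2-(prop-1-en-2-yl)hex-4-en-1-yl]-6-oxocyclohexa-1,3-dien-1-yl}-3-phenylpropanoic acid, via tris-TMS derivative 32 (not isolated)
Conditions: TMSOTf (6 equiv), 2,6-lutidine (8 equiv), CH2Cl2, 0 °C; then pH 4 citrate buffer, THF
Reagents that add atoms: none
Why: Silyl-triflate-mediated tert-butyl ester cleavage (loss of isobutene to a silyl ester that hydrolyses on work-up) avoids protic acid that would cyclise the prenyl groups onto the enols, and silylation of the ring enols keeps C3 from enolising.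

Step 23
Reactants: 33 the silyl-protected hydroxyacyl trione acid
Product: 35 (3R)-3-{(2R,3S,8S)-5-hydroxy-2,3-dimethyl-8-(3-methylbut-2-en-1-yl)-8-[(2R)-5-methyl-2-(prop-1-en-2-yl)hex-4-en-1-yl]-4,7-dioxo-3,4,7,8-tetrahydro-2H-chromen-6-yl}-3-phenylpropanoic acid (target), via free C2 alcohol 34 (not isolated)
Conditions: HF (48% aq), MeCN, 0 °C → rt
Reagents that add atoms: none
Why: Desilylation followed by reversible acid-catalysed cyclodehydration (vinylogous esterification) closes ring B on C8a, the only isomer that keeps the chelated C5–OH···O=C4 hydrogen bond, and because the C2–O bond is never broken the syn acid delivers the cis (2R,3S) dimethyl pattern.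

## Compound list

1 | 3-methylbut-2-enoyl chloride | CC(C)=CC(=O)Cl | starting material
2 | (S)-4-benzyl-3-(3-methylbut-2-enoyl)oxazolidin-2-one | CC(C)=CC(=O)N1[C@@H](Cc2ccccc2)COC1=O | intermediate
3 | prenyl bromide (1-bromo-3-methylbut-2-ene) | CC(C)=CCBr | starting material
4 | (S)-4-benzyl-3-[(2S)-5-methyl-2-(prop-1-en-2-yl)hex-4-enoyl]oxazolidin-2-one | C=C(C)[C@H](CC=C(C)C)C(=O)N1[C@@H](Cc2ccccc2)COC1=O | intermediate
5 | (S)-lavandulol | C=C(C)[C@H](CC=C(C)C)CO | intermediate
6 | (S)-lavandulyl iodide | C=C(C)[C@H](CC=C(C)C)CI | intermediate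
7 | methyl acetoacetate | CC(=O)CC(=O)OC | starting material
8 | methyl (4R)-2-acetyl-7-methyl-4-(prop-1-en-2-yl)oct-6-enoate (C2 epimers) | C=C(C)[C@H](CC=C(C)C)CC(C(C)=O)C(=O)OC | intermediate
9 | Z enamino ester of 8 with D-valine tert-butyl ester | C=C(C)[C@H](CC=C(C)C)C/C(C(=O)OC)=C(\C)N[C@H](C(C)C)C(=O)OC(C)(C)C | intermediate
10 | D-valine tert-butyl ester ketimine of 11 | C=C(C)[C@H](CC=C(C)C)C[C@](CC=C(C)C)(C(=O)OC)C(C)=N[C@H](C(C)C)C(=O)OC(C)(C)C | intermediate
11 | methyl (2S,4R)-2-acetyl-7-methyl-2-(3-methylbut-2-en-1-yl)-4-(prop-1-en-2-yl)oct-6-enoate (fragment A) | C=C(C)[C@H](CC=C(C)C)C[C@](CC=C(C)C)(C(=O)OC)C(C)=O | intermediate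
12 | benzaldehyde | O=Cc1ccccc1 | starting material
13 | dimethyl 2,4-diacetyl-3-phenylpentanedioate | COC(=O)C(C(C)=O)C(c1ccccc1)C(C(C)=O)C(=O)OC | intermediate
14 | 3-phenylglutaric acid | OC(=O)CC(c1ccccc1)CC(=O)O | intermediate
15 | 3-phenylglutaric anhydride | O=C1CC(c2ccccc2)CC(=O)O1 | intermediate
16 | (S)-5-methoxy-5-oxo-3-phenylpentanoic acid | COC(=O)C[C@H](CC(=O)O)c1ccccc1 | intermediate
17 | 1-tert-butyl 5-methyl (R)-3-phenylpentanedioate | COC(=O)C[C@H](CC(=O)OC(C)(C)C)c1ccccc1 | intermediate
18 | (R)-5-tert-butoxy-5-oxo-3-phenylpentanoic acid | OC(=O)C[C@H](CC(=O)OC(C)(C)C)c1ccccc1 | intermediate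
19 | tert-butyl (R)-5-(1H-benzotriazol-1-yl)-5-oxo-3-phenylpentanoate (fragment B) | O=C(C[C@H](CC(=O)OC(C)(C)C)c1ccccc1)n1nnc2ccccc12 | intermediate
20 | propionyl chloride | CCC(=O)Cl | starting material
21 | (S)-4-benzyl-3-propionyloxazolidin-2-one | CCC(=O)N1[C@@H](Cc2ccccc2)COC1=O | intermediate
22 | acetaldehyde | CC=O | starting material
23 | dibutylboron Z enolate of 21 | C/C=C(\OB(CCCC)CCCC)N1[C@@H](Cc2ccccc2)COC1=O | intermediate
24 | dibutylboron aldolate of 25 | CCCCB(CCCC)O[C@H](C)[C@H](C)C(=O)N1[C@@H](Cc2ccccc2)COC1=O | intermediate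
25 | (S)-4-benzyl-3-[(2S,3R)-3-hydroxy-2-methylbutanoyl]oxazolidin-2-one | O[C@H](C)[C@H](C)C(=O)N1[C@@H](Cc2ccccc2)COC1=O | intermediate
26 | (S)-4-benzyl-3-[(2S,3R)-3-(tert-butyldimethylsilyloxy)-2-methylbutanoyl]oxazolidin-2-one | CC(C)(C)[Si](C)(C)O[C@H](C)[C@H](C)C(=O)N1[C@@H](Cc2ccccc2)COC1=O | intermediate
27 | (2S,3R)-3-(tert-butyldimethylsilyloxy)-2-methylbutaneperoxoic acid | CC(C)(C)[Si](C)(C)O[C@H](C)[C@H](C)C(=O)OO | intermediate
28 | (2S,3R)-3-(tert-butyldimethylsilyloxy)-2-methylbutanoic acid (fragment C) | CC(C)(C)[Si](C)(C)O[C@H](C)[C@H](C)C(=O)O | intermediate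
29 | open-chain β-diketone diester (C7 methyl ester, side-chain tert-butyl ester) | C=C(C)[C@H](CC=C(C)C)C[C@](CC=C(C)C)(C(=O)OC)C(=O)CC(=O)C[C@H](CC(=O)OC(C)(C)C)c1ccccc1 | intermediate
30 | ring A trione tert-butyl ester (drawn as the 5,8a-dienol 7-ketone) | C=C(C)[C@H](CC=C(C)C)C[C@]1(CC=C(C)C)C(=O)C([C@H](CC(=O)OC(C)(C)C)c2ccccc2)=C(O)C=C1O | intermediate
31 | C4a-acylated trione tert-butyl ester with TBS ether | C=C(C)[C@H](CC=C(C)C)C[C@]1(CC=C(C)C)C(=O)C([C@H](CC(=O)OC(C)(C)C)c2ccccc2)=C(O)C(C(=O)[C@@H](C)[C@@H](C)O[Si](C)(C)C(C)(C)C)=C1O | intermediate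
32 | trimethylsilyl ester bis(trimethylsilyl enol ether) of 33 | C=C(C)[C@H](CC=C(C)C)C[C@]1(CC=C(C)C)C(=O)C([C@H](CC(=O)O[Si](C)(C)C)c2ccccc2)=C(O[Si](C)(C)C)C(C(=O)[C@@H](C)[C@@H](C)O[Si](C)(C)C(C)(C)C)=C1O[Si](C)(C)C | intermediate
33 | C4a-acylated trione free acid with TBS ether | C=C(C)[C@H](CC=C(C)C)C[C@]1(CC=C(C)C)C(=O)C([C@H](CC(=O)O)c2ccccc2)=C(O)C(C(=O)[C@@H](C)[C@@H](C)O[Si](C)(C)C(C)(C)C)=C1O | intermediate
34 | C4a-[(2S,3R)-3-hydroxy-2-methylbutanoyl] trione free acid | C=C(C)[C@H](CC=C(C)C)C[C@]1(CC=C(C)C)C(=O)C([C@H](CC(=O)O)c2ccccc2)=C(O)C(C(=O)[C@@H](C)[C@@H](C)O)=C1O | intermediate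
35 | CNP0150579.4 | C=C(C)[C@H](CC=C(C)C)C[C@]1(CC=C(C)C)C(=O)C([C@H](CC(=O)O)c2ccccc2)=C(O)C2=C1O[C@H](C)[C@H](C)C2=O | target

## Step count

Total step count: 23.
Longest linear sequence: 12 steps (steps 1–7, then 19–23). The fragment B line (steps 8–14, then 19–23) is equally long.

## Steps most likely to fail

**Step 7 (quaternary centre).** The enamine carries a bulky, already chiral α-substituent, so both the rate and the matched or mismatched selectivity are uncertain. The fallback gives up asymmetric induction and uses the fixed lavandulyl centre as a resolving handle. It sets out from 8 and comes back at 11. Direct alkylation of 8 with 3 (K2CO3, acetone, reflux) gives 11 together with its C2 epimer methyl (2R,4R)-2-acetyl-7-methyl-2-(3-methylbut-2-en-1-yl)-4-(prop-1-en-2-yl)oct-6-enoate F1. The two are diastereomers and are separated by preparative HPLC on silver-nitrate-impregnated silica. Only 11 is carried on.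

**Step 20 (Dieckmann closure).** A polyanion has to attack a neopentyl-type methyl ester. The possible failures are O-lactonisation to a pyran-2,4-dione or simple recovery of 29. The fallback raises the electrophilicity of C7 before the fragments are joined. It sets out from 11 and comes back at 30.
- Treating 11 with AlMe3 and EtSH (CH2Cl2, 0 °C → rt) gives the S-ethyl thioester of fragment A F2, which has no α-hydrogen and cannot self-enolise.
- Soft-enolisation acylation of F2 with 19, as in step 19, gives the thioester β-diketone F3.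
- LDA at −78 °C then closes ring A with loss of ethanethiolate, at a temperature where lactonisation and ester-enolate side reactions are frozen out, and delivers 30.

**Step 23 (regiochemistry and integrity of ring B).** Closure on the C5 oxygen, addition of an enol to a prenyl group, or C3 epimerisation could all compete. The fallback removes the regiochemical choice by using the side-chain acid as an internal blocking group. It sets out from 30 and comes back at 35.
- TMSOTf/2,6-lutidine on 30 gives the ring A trione free acid F4.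
- EDC·HCl (CH2Cl2, 0 °C) lactonises F4 onto the less hindered C5 oxygen, because the C7 oxygen is flanked by the quaternary C8. This gives the C5–O enol δ-lactone F5.
- DCC/DMAP acylation of F5 with 28 gives the C4a-acylated lactone F6.
- HF·pyridine (MeCN, 0 °C) can now close ring B only on C8a, which gives the tricyclic pyranone lactone F7.
- The activated enol lactone is opened with LiOH (2 equiv, THF/H2O, 0 °C) to give 35. The product is present as its dianion, which protects C3.

## Further compounds

F1 | step 7 | methyl (2R,4R)-2-acetyl-7-methyl-2-(3-methylbut-2-en-1-yl)-4-(prop-1-en-2-yl)oct-6-enoate | C=C(C)[C@H](CC=C(C)C)C[C@@](CC=C(C)C)(C(=O)OC)C(C)=O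
F2 | step 20 | S-ethyl (2S,4R)-2-acetyl-7-methyl-2-(3-methylbut-2-en-1-yl)-4-(prop-1-en-2-yl)oct-6-enethioate | C=C(C)[C@H](CC=C(C)C)C[C@](CC=C(C)C)(C(=O)SCC)C(C)=O
F3 | step 20 | analogue of 29 with an S-ethyl thioester at C7 | C=C(C)[C@H](CC=C(C)C)C[C@](CC=C(C)C)(C(=O)SCC)C(=O)CC(=O)C[C@H](CC(=O)OC(C)(C)C)c1ccccc1
F4 | step 23 | free carboxylic acid of 30 | C=C(C)[C@H](CC=C(C)C)C[C@]1(CC=C(C)C)C(=O)C([C@H](CC(=O)O)c2ccccc2)=C(O)C=C1O
F5 | step 23 | enol δ-lactone of F4 closed on the C5 oxygen | C=C(C)[C@H](CC=C(C)C)C[C@]1(CC=C(C)C)C(=O)C2=C(OC(=O)C[C@@H]2c3ccccc3)C=C1O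
F6 | step 23 | F5 bearing the (2S,3R)-3-(tert-butyldimethylsilyloxy)-2-methylbutanoyl group at C4a | C=C(C)[C@H](CC=C(C)C)C[C@]1(CC=C(C)C)C(=O)C2=C(OC(=O)C[C@@H]2c3ccccc3)C(C(=O)[C@@H](C)[C@@H](C)O[Si](C)(C)C(C)(C)C)=C1O
F7 | step 23 | C5–O enol δ-lactone of the target (rings A and B closed) | C=C(C)[C@H](CC=C(C)C)C[C@]1(CC=C(C)C)C(=O)C2=C(OC(=O)C[C@@H]2c3ccccc3)C4=C1O[C@H](C)[C@H](C)C4=O
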